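The number to start from is 0.0554 min⁻¹, the rate constant with which other conformer turns back into starting material, larger than the 0.023 min⁻¹ with which it goes on to isomer of the product.

    starting material ⇌ other conformer (K1 = 9.2, k1 = 0.51 min⁻¹)
    starting material → target (k2 = 0.035 min⁻¹)
    other conformer → isomer of the product (k3 = 0.023 min⁻¹)
    solid substrate ⇌ starting material, rate k4*(cs4 - [starting material]) while solid is left; crystals form when [starting material] > cs4 (cs4 = 38 mM, k4 = 0.80 min⁻¹)

solid substrate 0.050 M; time 8.0 h

1. why nothing more happens at 8.0 h, or that something still does (for what has run out or reacted, a solid counts together with what of it has only dissolved; other conformer counts as not reacted) (forward and back rates have come level / all of the solid substrate has reacted / it is still moving)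
2. the target standing at 8.0 h, as a percentage of the solid substrate charged
3. the isomer of the product standing at 8.0 h, as a percentage of the solid substrate charged

- solid substrate is a solid; its amount is given per volume of the solution
- at the start none of the solid substrate is in solution
- in a conversion other conformer counts as not yet reacted
- what has only dissolved of solid substrate counts as not reacted
- the reaction counts as stopped when no species that holds the solid substrate changes by six tenths of a point or more over the second half of the time
- run time (flask): 8.0 h

You see two peaks, c(target) and c(isomer of the product), and you want their split. My own reckoning uses a small table of exits, one row per dissolved pool:

- starting material: on to target 0.035 min⁻¹; across to other conformer 0.51 min⁻¹; chance per visit of leaving for a product 6.42%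
- other conformer: on to isomer of the product 0.023 min⁻¹; back 0.0554 min⁻¹; chance per visit of leaving for a product 29.3%

The first row says that a molecule in starting material usually crosses over, and reaches target on 6.42% of its visits. The second row says that a molecule in other conformer leaves for isomer of the product on 29.3% of its visits and otherwise returns. Set against each other, each visit to starting material gives target 6.42% and isomer of the product 27.4%. That yields 19.0%, the target share, a selectivity: the chance that a molecule entering as starting material ends as target, with every return counted. The two exits weighted by K1, the Curtin–Hammett ratio, give 14.2%, but that weighting holds the pools at K1 throughout, and in this flask the material enters as starting material, so I keep the target share.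

With the pools near K1, their drain has a half-life of 0.478 h, and the run lasts 16.7 such half-lives. So I expect the solid substrate to have reacted through, leaving target at 19.0% and isomer of the product at 81.0%.

The forecast says all of the solid substrate has reacted, with 19% target and 81% isomer of the product: “The split is fixed by branching rather than by time”.

The flask gives all of the solid substrate has reacted, with 19.0% target and 81.0% isomer of the product. The largest change of any share over the second half of the time is 0.28 percentage points. Applied to the charge of 0.050 M, the target share gives 9.50 mM of target.

For the neighbour charged with 0.12 M, the same constants give a target share of 19.0%, which is 22.8 mM of target. Computed, that neighbour holds 19.0% target and 81.0% isomer of the product.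

The constants are made up; what happens was integrated by code.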